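**Assumption:** the target is made exactly as drawn. Locants C1–C9 follow the seco-acid chain: C1 = lactone carbonyl, C8 = carbon carrying the ring oxygen, C9 = its methyl; ring position n+1 of the oxonan-2-one equals chain carbon n.

**Retrosynthetic overview**
1. Target 22 ⇐ epoxy ester 21: water opens the 4,5-epoxide at C4 with inversion, and the side-chain silyl ether falls in the same operation.
2. 21 ⇐ epoxy alcohol 11 + side-chain acid 20 (esterification at C7–OH); 11 ⇐ cyclic alkene 10 by hydroxyl-directed epoxidation.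
3. 10, the nine-membered lactone, ⇐ diene ester 9 by ring-closing metathesis at C4=C5.
4. 9 ⇐ acid 5 + propanal + (Z)-crotylboronate: enamine-catalysed α-acyloxylation makes the C8–O ester bond and sets C8, and crotylboration sets C6 and C7; 5 ⇐ propanal + methacrolein by proline cross-aldol (C2, C3).
5. 20 ⇐ octanal by proline α-aminoxylation (C4′) and Z-selective olefination. Ring order: the lactone is closed first, the oxirane is then made and opened last; the side-chain butenolide is formed and reopened before coupling.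

**Step 1**
Reactants: 1 propanal; 2 methacrolein (2-methylprop-2-enal)
Product: 3 (2S,3R)-3-hydroxy-2,4-dimethylpent-4-enal
Conditions: L-proline (10 mol %), DMF, 4 °C; 1 added by syringe pump over 20 h to 2 (5 equiv); crude used at once
Reagents that add atoms: none
Why: Proline-catalysed direct cross-aldol reaction in which the (E)-enamine of 1 adds to the Re face of the non-enolisable aldehyde 2 through the carboxylic-acid-bound chair transition state, giving the anti (2S,3R) aldol, and slow addition of the donor suppresses propanal self-aldolisation.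

**Step 2**
Reactants: 3 (2S,3R)-3-hydroxy-2,4-dimethylpent-4-enal
Product: 4 (2S,3R)-3-hydroxy-2,4-dimethylpent-4-enoic acid
Conditions: NaClO2, NaH2PO4, 2-methylbut-2-ene (10 equiv), t-BuOH/H2O, 0 °C
Reagents that add atoms: sodium chlorite, [Na+].[O-]Cl=O
Why: Pinnick oxidation converts the aldehyde to the acid under buffered conditions that do not epimerise C2 or dehydrate the aldol, and the alkene scavenger protects the 1,1-disubstituted olefin from HOCl.

**Step 3**
Reactants: 4 (2S,3R)-3-hydroxy-2,4-dimethylpent-4-enoic acid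
Product: 5 (2S,3R)-3-acetoxy-2,4-dimethylpent-4-enoic acid
Conditions: Ac2O (2.5 equiv), pyridine, CH2Cl2, 0 °C to rt; then H2O/THF
Reagents that add atoms: acetic anhydride, CC(=O)OC(C)=O
Why: Simple O-acetylation of the secondary alcohol installs the C3 acetate of the target early, the transient mixed anhydride being hydrolysed in the aqueous quench and the low temperature avoiding β-elimination.

**Step 4**
Reactants: 5 (2S,3R)-3-acetoxy-2,4-dimethylpent-4-enoic acid; 1 propanal
Product: 7 (2S)-1-oxopropan-2-yl (2S,3R)-3-acetoxy-2,4-dimethylpent-4-enoate, via diacyl peroxide 6 (not isolated)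
Conditions: (a) urea–hydrogen peroxide (0.5 equiv), N,N'-dicyclohexylcarbodiimide (1.0 equiv), CH2Cl2, −20 °C, cold filtration; (b) filtrate added to 1 (3 equiv), (S)-2-(triphenylmethyl)pyrrolidine (10 mol %), hydroquinone (10 mol %), THF, 0 °C; cold aq. NaHCO3 wash (recovers 5); volatiles removed at 0 °C, crude used at once
Reagents that add atoms: urea–hydrogen peroxide, OO.NC(N)=O
Why: Proposed new method: enamine-catalysed α-acyloxylation of an aldehyde in which the transferred acyloxy group is a functionalised, stereodefined aliphatic carboxylate instead of benzoate – the (E)-enamine of 1, shielded on one face by the trityl group, attacks a peroxide oxygen of symmetrical peroxide 6 by SN2 displacement at oxygen from the open face, expelling the carboxylate of 5 (recovered), which forges the C8–O ester bond of the future lactone and sets C8 as S, with hydroquinone suppressing amine-induced radical decomposition of the peroxide; the closest known reaction type is the secondary-amine-catalysed α-benzoyloxylation of aldehydes with dibenzoyl peroxide.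

**Step 5**
Reactants: 7 (2S)-1-oxopropan-2-yl (2S,3R)-3-acetoxy-2,4-dimethylpent-4-enoate; 8 2-[(2Z)-but-2-en-1-yl]-4,4,5,5-tetramethyl-1,3,2-dioxaborolane
Product: 9 (2S,3R,4S)-3-hydroxy-4-methylhex-5-en-2-yl (2S,3R)-3-acetoxy-2,4-dimethylpent-4-enoate
Conditions: 8 (1.5 equiv), toluene (1 M), −20 °C to rt, 24 h; pH 7 phosphate buffer work-up
Reagents that add atoms: none
Why: Substrate-controlled crotylboration through a closed chair transition state, in which the Z-boronate gives the 6,7-syn relationship and Felkin–Anh attack anti to the α-acyloxy group gives the 7,8-anti relationship, so C6 (S) and C7 (R) are set from C8.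

**Step 6**
Reactants: 9 (2S,3R,4S)-3-hydroxy-4-methylhex-5-en-2-yl (2S,3R)-3-acetoxy-2,4-dimethylpent-4-enoate
Product: 10 (3S,4R,5Z,7S,8R,9S)-8-hydroxy-3,5,7,9-tetramethyl-2-oxo-1-oxacyclonon-5-en-4-yl acetate
Conditions: second-generation Grubbs catalyst RuCl2(=CHPh)(H2IMes)(PCy3) (10 mol %), 1,4-benzoquinone (20 mol %), toluene (1 mM), 80 °C, slow addition of 9
Reagents that add atoms: none
Why: Ring-closing metathesis in which ruthenium loads on the unhindered C5 vinyl group and closes onto the 1,1-disubstituted C4 alkene, a nine-membered ring allowing only the Z (ring-cis) trisubstituted olefin; the side chain is deliberately absent because a homoallylic enoate would instead close to a six-membered unsaturated lactone.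

**Step 7**
Reactants: 10 (3S,4R,5Z,7S,8R,9S)-8-hydroxy-3,5,7,9-tetramethyl-2-oxo-1-oxacyclonon-5-en-4-yl acetate
Product: 11 (3S,4R,5S,6S,7R,8R,9S)-5,6-epoxy-8-hydroxy-3,5,7,9-tetramethyl-2-oxooxonan-4-yl acetate
Conditions: VO(acac)2 (10 mol %), t-BuOOH (2 equiv, in decane), CH2Cl2, 0 °C to rt
Reagents that add atoms: tert-butyl hydroperoxide, CC(C)(C)OO
Why: Hydroxyl-directed vanadium-catalysed epoxidation in which the vanadium alkoxide of the homoallylic C7–OH delivers oxygen to the alkene face syn to that hydroxyl, which is also the face anti to the C6 methyl, giving the (4S,5S) epoxide (chain numbering) cis to both C7–OH and C3–OAc.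

**Step 8**
Reactants: 12 octanal; 13 ethyl 2-(diphenoxyphosphoryl)acetate
Product: 15 ethyl (2Z,4R)-4-(phenylaminooxy)dec-2-enoate, via aminooxy aldehyde 14 (not isolated)
Conditions: L-proline (20 mol %), PhNO (1.0 equiv), 12 (1.2 equiv), MeCN, −20 °C; then added to 13/NaH (1.5 equiv), THF, −78 to −20 °C
Reagents that add atoms: nitrosobenzene, O=Nc1ccccc1
Why: Proline-catalysed α-aminoxylation (O-selective nitroso aldol reaction) delivers oxygen to the enamine face directed by the carboxylic acid and sets C4′ as R, and the Ando variant of the Horner–Wadsworth–Emmons reaction then gives the Z-enoate from the α-oxygenated aldehyde.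

**Step 9**
Reactants: 15 ethyl (2Z,4R)-4-(phenylaminooxy)dec-2-enoate
Product: 17 (5R)-5-hexylfuran-2(5H)-one, via hydroxy ester 16 (not isolated)
Conditions: Cu(OAc)2 (30 mol %), EtOH, rt; then p-TsOH·H2O (5 mol %), 40 °C
Reagents that add atoms: none
Why: Copper-catalysed N–O bond cleavage frees the γ-hydroxyl without touching the stereocentre, and the Z-γ-hydroxy ester lactonises to the stable, easily purified butenolide, which also proves the Z geometry.

**Step 10**
Reactants: 17 (5R)-5-hexylfuran-2(5H)-one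
Product: 20 (2Z,4R)-4-(triethylsilyloxy)dec-2-enoic acid, via lithium hydroxy enoate 18 (not isolated), via bis-silyl derivative 19 (not isolated)
Conditions: LiOH·H2O (1.05 equiv), THF/H2O, 0 °C, 30 min; evaporate; Et3SiCl (2.5 equiv), imidazole, DMF, 0 °C; then MeOH/H2O, pH 5 buffer work-up
Reagents that add atoms: lithium hydroxide, [Li+].[OH-]; chlorotriethylsilane, CC[Si](Cl)(CC)CC
Why: Saponification opens the lactone at the acyl carbon with the Z geometry and C4′ untouched, silylation traps the hydroxyl before it can relactonise, and the labile silyl ester is hydrolysed selectively in the aqueous work-up.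

**Step 11**
Reactants: 11 (3S,4R,5S,6S,7R,8R,9S)-5,6-epoxy-8-hydroxy-3,5,7,9-tetramethyl-2-oxooxonan-4-yl acetate; 20 (2Z,4R)-4-(triethylsilyloxy)dec-2-enoic acid
Product: 21 (3S,4R,5S,6S,7R,8R,9S)-4-acetoxy-5,6-epoxy-3,5,7,9-tetramethyl-2-oxooxonan-8-yl (2Z,4R)-4-(triethylsilyloxy)dec-2-enoate
Conditions: 20 (1.5 equiv), 2-methyl-6-nitrobenzoic anhydride (1.5 equiv), DMAP (0.2 equiv), Et3N (3 equiv), CH2Cl2, rt
Reagents that add atoms: none
Why: Shiina mixed-anhydride esterification acylates the only free hydroxyl (C7–OH) under mild conditions, and the bulky γ-silyloxy group shields the β-carbon of the Z-enoate against DMAP-induced isomerisation.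

**Step 12**
Reactants: 21 (3S,4R,5S,6S,7R,8R,9S)-4-acetoxy-5,6-epoxy-3,5,7,9-tetramethyl-2-oxooxonan-8-yl (2Z,4R)-4-(triethylsilyloxy)dec-2-enoate
Product: 22 (3S,4R,5R,6S,7S,8R,9S)-4-acetoxy-5,6-dihydroxy-3,5,7,9-tetramethyl-2-oxooxonan-8-yl (2Z,4R)-4-hydroxydec-2-enoate (target)
Conditions: HClO4 (0.2 equiv, 0.05 M aq.), THF/H2O (3:1), 0 °C, 1–2 h; NaHCO3 quench at 0 °C; neutral silica, cold
Reagents that add atoms: water, O
Why: Acid-catalysed epoxide hydrolysis in which water attacks the tertiary C4 from the face opposite the oxirane oxygen (inversion at C4, retention at C5) to give the trans 4,5-diol (4R,5S), the cis-disposed C3 acetate being unable to participate, while the same dilute acid cleaves the triethylsilyl ether.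

**Compound list**
1 | propanal | CCC=O | starting material
2 | methacrolein (2-methylprop-2-enal) | CC(=C)C=O | starting material
3 | (2S,3R)-3-hydroxy-2,4-dimethylpent-4-enal | C=C(C)[C@H](O)[C@H](C)C=O | intermediate
4 | (2S,3R)-3-hydroxy-2,4-dimethylpent-4-enoic acid | C=C(C)[C@H](O)[C@H](C)C(=O)O | intermediate
5 | (2S,3R)-3-acetoxy-2,4-dimethylpent-4-enoic acid | C=C(C)[C@H](OC(C)=O)[C@H](C)C(=O)O | intermediate
6 | bis[(2S,3R)-3-acetoxy-2,4-dimethylpent-4-enoyl] peroxide | C=C(C)[C@H](OC(C)=O)[C@H](C)C(=O)OOC(=O)[C@@H](C)[C@@H](OC(C)=O)C(C)=C | intermediate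
7 | (2S)-1-oxopropan-2-yl (2S,3R)-3-acetoxy-2,4-dimethylpent-4-enoate | C=C(C)[C@H](OC(C)=O)[C@H](C)C(=O)O[C@@H](C)C=O | intermediate
8 | 2-[(2Z)-but-2-en-1-yl]-4,4,5,5-tetramethyl-1,3,2-dioxaborolane | C/C=C\CB1OC(C)(C)C(C)(C)O1 | starting material
9 | (2S,3R,4S)-3-hydroxy-4-methylhex-5-en-2-yl (2S,3R)-3-acetoxy-2,4-dimethylpent-4-enoate | C=C(C)[C@H](OC(C)=O)[C@H](C)C(=O)O[C@@H](C)[C@H](O)[C@@H](C)C=C | intermediate
10 | (3S,4R,5Z,7S,8R,9S)-8-hydroxy-3,5,7,9-tetramethyl-2-oxo-1-oxacyclonon-5-en-4-yl acetate | O[C@@H]1[C@@H](C)/C=C(C)\[C@H](OC(C)=O)[C@H](C)C(=O)O[C@H]1C | intermediate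
11 | (3S,4R,5S,6S,7R,8R,9S)-5,6-epoxy-8-hydroxy-3,5,7,9-tetramethyl-2-oxooxonan-4-yl acetate | O[C@@H]1[C@@H](C)[C@H]2[C@](C)(O2)[C@H](OC(C)=O)[C@H](C)C(=O)O[C@H]1C | intermediate
12 | octanal | CCCCCCCC=O | starting material
13 | ethyl 2-(diphenoxyphosphoryl)acetate | CCOC(=O)CP(=O)(Oc1ccccc1)Oc1ccccc1 | starting material
14 | (2R)-2-(phenylaminooxy)octanal | CCCCCC[C@@H](ONc1ccccc1)C=O | intermediate
15 | ethyl (2Z,4R)-4-(phenylaminooxy)dec-2-enoate | CCCCCC[C@@H](ONc1ccccc1)/C=C\C(=O)OCC | intermediate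
16 | ethyl (2Z,4R)-4-hydroxydec-2-enoate | CCCCCC[C@@H](O)/C=C\C(=O)OCC | intermediate
17 | (5R)-5-hexylfuran-2(5H)-one | CCCCCC[C@@H]1C=CC(=O)O1 | intermediate
18 | lithium (2Z,4R)-4-hydroxydec-2-enoate | CCCCCC[C@@H](O)/C=C\C(=O)[O-].[Li+] | intermediate
19 | triethylsilyl (2Z,4R)-4-(triethylsilyloxy)dec-2-enoate | CCCCCC[C@@H](O[Si](CC)(CC)CC)/C=C\C(=O)O[Si](CC)(CC)CC | intermediate
20 | (2Z,4R)-4-(triethylsilyloxy)dec-2-enoic acid | CCCCCC[C@@H](O[Si](CC)(CC)CC)/C=C\C(=O)O | intermediate
21 | (3S,4R,5S,6S,7R,8R,9S)-4-acetoxy-5,6-epoxy-3,5,7,9-tetramethyl-2-oxooxonan-8-yl (2Z,4R)-4-(triethylsilyloxy)dec-2-enoate | CCCCCC[C@@H](O[Si](CC)(CC)CC)/C=C\C(=O)O[C@@H]1[C@@H](C)[C@H]2[C@](C)(O2)[C@H](OC(C)=O)[C@H](C)C(=O)O[C@H]1C | intermediate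
22 | (3S,4R,5R,6S,7S,8R,9S)-4-acetoxy-5,6-dihydroxy-3,5,7,9-tetramethyl-2-oxooxonan-8-yl (2Z,4R)-4-hydroxydec-2-enoate | CCCCCC[C@@H](O)/C=C\C(=O)O[C@@H]1[C@@H](C)[C@H](O)[C@@](C)(O)[C@H](OC(C)=O)[C@H](C)C(=O)O[C@H]1C | target

**Totals**
Total step count: 12. Longest linear sequence: 9 steps (steps 1–7, 11, 12); steps 8–10 make the side-chain acid.

**Three steps most likely to fail**

Step 4 (proposed new method). The secondary-alkyl diacyl peroxide 6 may decompose (carboxy inversion, radical loss of CO2) or acylate the amine catalyst faster than the enamine attacks it. The fallback uses known chemistry only; it sets out from 1 and 5 and comes back at 9. Propanal 1 is α-benzoyloxylated with dibenzoyl peroxide under the same amine catalyst to give (2S)-1-oxopropan-2-yl benzoate F1. Crotylboration with 8 as in step 5 gives (2S,3R,4S)-3-hydroxy-4-methylhex-5-en-2-yl benzoate F2. TBSCl/imidazole gives (2S,3R,4S)-3-(tert-butyldimethylsilyloxy)-4-methylhex-5-en-2-yl benzoate F3, and K2CO3/MeOH at 0 °C removes the benzoate to give (2S,3R,4S)-3-(tert-butyldimethylsilyloxy)-4-methylhex-5-en-2-ol F4. Shiina esterification with acid 5 gives (2S,3R,4S)-3-(tert-butyldimethylsilyloxy)-4-methylhex-5-en-2-yl (2S,3R)-3-acetoxy-2,4-dimethylpent-4-enoate F5, and HF·pyridine frees the C7 hydroxyl to return to 9.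

Step 6. Closure of a nine-membered ring onto a hindered 1,1-disubstituted olefin may lose to dimerisation at the C5 vinyl group. The fallback is a relay ring-closing metathesis; it sets out from 1 (with commercial hex-5-enal and 2-(triphenylphosphoranylidene)propanal) and comes back at 10. A Wittig reaction gives (2E)-2-methylocta-2,7-dienal F6, which replaces methacrolein in steps 1–5. These give in turn (2S,3R,4E)-3-hydroxy-2,4-dimethyldeca-4,9-dienal F7, (2S,3R,4E)-3-hydroxy-2,4-dimethyldeca-4,9-dienoic acid F8, (2S,3R,4E)-3-acetoxy-2,4-dimethyldeca-4,9-dienoic acid F9, bis[(2S,3R,4E)-3-acetoxy-2,4-dimethyldeca-4,9-dienoyl] peroxide F10, (2S)-1-oxopropan-2-yl (2S,3R,4E)-3-acetoxy-2,4-dimethyldeca-4,9-dienoate F11 and (2S,3R,4S)-3-hydroxy-4-methylhex-5-en-2-yl (2S,3R,4E)-3-acetoxy-2,4-dimethyldeca-4,9-dienoate F12. With the same ruthenium catalyst the metal loads on the unhindered terminal alkene of the relay arm, extrudes cyclopentene and is thereby placed on C4, from where closure onto the C5 vinyl group gives 10. This fallback still relies on step 4 chemistry for its own ester bond; if step 4 has also failed, the same relay acid F9 is joined to alcohol F4 by the esterification route of the first fallback.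

Step 12. The freed γ-hydroxy Z-enoate can lactonise to butenolide 17 with loss of the macrolide under aqueous acid, and the free C4 hydroxyl (or the lactone carbonyl during epoxide opening) can trigger translactonisation to a γ-lactone. The fallback separates the two events with a sturdier silyl group; it sets out from 17 and 11 and comes back at 22. Butenolide 17 is opened to 18 as in step 10 and silylated with TBSCl/imidazole to tert-butyldimethylsilyl (2Z,4R)-4-(tert-butyldimethylsilyloxy)dec-2-enoate F13, whose silyl ester is cleaved with K2CO3 in MeOH/H2O to give (2Z,4R)-4-(tert-butyldimethylsilyloxy)dec-2-enoic acid F14. Esterification with 11 as in step 11 gives (3S,4R,5S,6S,7R,8R,9S)-4-acetoxy-5,6-epoxy-3,5,7,9-tetramethyl-2-oxooxonan-8-yl (2Z,4R)-4-(tert-butyldimethylsilyloxy)dec-2-enoate F15. The epoxide is hydrolysed with dilute HClO4 while the silyl ether stays on, giving (3S,4R,5R,6S,7S,8R,9S)-4-acetoxy-5,6-dihydroxy-3,5,7,9-tetramethyl-2-oxooxonan-8-yl (2Z,4R)-4-(tert-butyldimethylsilyloxy)dec-2-enoate F16. Pyridine-buffered HF·pyridine in THF at 0 °C as the last operation then liberates 22.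

**Further compounds**
F1 | step 4 | (2S)-1-oxopropan-2-yl benzoate | C[C@H](OC(=O)c1ccccc1)C=O
F2 | step 4 | (2S,3R,4S)-3-hydroxy-4-methylhex-5-en-2-yl benzoate | O=C(O[C@@H](C)[C@H](O)[C@@H](C)C=C)c1ccccc1
F3 | step 4 | (2S,3R,4S)-3-(tert-butyldimethylsilyloxy)-4-methylhex-5-en-2-yl benzoate | O=C(O[C@@H](C)[C@H](O[Si](C)(C)C(C)(C)C)[C@@H](C)C=C)c1ccccc1
F4 | step 4 | (2S,3R,4S)-3-(tert-butyldimethylsilyloxy)-4-methylhex-5-en-2-ol | O[C@@H](C)[C@H](O[Si](C)(C)C(C)(C)C)[C@@H](C)C=C
F5 | step 4 | (2S,3R,4S)-3-(tert-butyldimethylsilyloxy)-4-methylhex-5-en-2-yl (2S,3R)-3-acetoxy-2,4-dimethylpent-4-enoate | C=C(C)[C@H](OC(C)=O)[C@H](C)C(=O)O[C@@H](C)[C@H](O[Si](C)(C)C(C)(C)C)[C@@H](C)C=C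
F6 | step 6 | (2E)-2-methylocta-2,7-dienal | C=CCCC/C=C(\C)C=O
F7 | step 6 | (2S,3R,4E)-3-hydroxy-2,4-dimethyldeca-4,9-dienal | C=CCCC/C=C(\C)[C@H](O)[C@H](C)C=O
F8 | step 6 | (2S,3R,4E)-3-hydroxy-2,4-dimethyldeca-4,9-dienoic acid | C=CCCC/C=C(\C)[C@H](O)[C@H](C)C(=O)O
F9 | step 6 | (2S,3R,4E)-3-acetoxy-2,4-dimethyldeca-4,9-dienoic acid | C=CCCC/C=C(\C)[C@H](OC(C)=O)[C@H](C)C(=O)O
F10 | step 6 | bis[(2S,3R,4E)-3-acetoxy-2,4-dimethyldeca-4,9-dienoyl] peroxide | C=CCCC/C=C(\C)[C@H](OC(C)=O)[C@H](C)C(=O)OOC(=O)[C@@H](C)[C@@H](OC(C)=O)/C(C)=C/CCCC=C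
F11 | step 6 | (2S)-1-oxopropan-2-yl (2S,3R,4E)-3-acetoxy-2,4-dimethyldeca-4,9-dienoate | C=CCCC/C=C(\C)[C@H](OC(C)=O)[C@H](C)C(=O)O[C@@H](C)C=O
F12 | step 6 | (2S,3R,4S)-3-hydroxy-4-methylhex-5-en-2-yl (2S,3R,4E)-3-acetoxy-2,4-dimethyldeca-4,9-dienoate | C=CCCC/C=C(\C)[C@H](OC(C)=O)[C@H](C)C(=O)O[C@@H](C)[C@H](O)[C@@H](C)C=C
F13 | step 12 | tert-butyldimethylsilyl (2Z,4R)-4-(tert-butyldimethylsilyloxy)dec-2-enoate | CCCCCC[C@@H](O[Si](C)(C)C(C)(C)C)/C=C\C(=O)O[Si](C)(C)C(C)(C)C
F14 | step 12 | (2Z,4R)-4-(tert-butyldimethylsilyloxy)dec-2-enoic acid | CCCCCC[C@@H](O[Si](C)(C)C(C)(C)C)/C=C\C(=O)O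
F15 | step 12 | (3S,4R,5S,6S,7R,8R,9S)-4-acetoxy-5,6-epoxy-3,5,7,9-tetramethyl-2-oxooxonan-8-yl (2Z,4R)-4-(tert-butyldimethylsilyloxy)dec-2-enoate | CCCCCC[C@@H](O[Si](C)(C)C(C)(C)C)/C=C\C(=O)O[C@@H]1[C@@H](C)[C@H]2[C@](C)(O2)[C@H](OC(C)=O)[C@H](C)C(=O)O[C@H]1C
F16 | step 12 | (3S,4R,5R,6S,7S,8R,9S)-4-acetoxy-5,6-dihydroxy-3,5,7,9-tetramethyl-2-oxooxonan-8-yl (2Z,4R)-4-(tert-butyldimethylsilyloxy)dec-2-enoate | CCCCCC[C@@H](O[Si](C)(C)C(C)(C)C)/C=C\C(=O)O[C@@H]1[C@@H](C)[C@H](O)[C@@](C)(O)[C@H](OC(C)=O)[C@H](C)C(=O)O[C@H]1C
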